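**Retrosynthetic overview**

1. The target comes from allyl-ester cleavage and CBS reduction of the C2 ketone of a macrocyclic α-methylene ketone; the C9 angelate is put on the C9–OH freed by opening a bridging γ-lactone (C14 carboxyl to C9–O).
2. The 11-membered ring is closed at C1–C11, the bond made in the 1,11-cyclisation of farnesyl diphosphate to the humulyl cation, by a cation–olefin closure: tertiary C11 cation (from a tertiary chloride) plus the C1 terminus of a 2-silyloxydiene.
3. The open-chain chloro keto-lactone comes from a Horner–Wadsworth–Emmons reaction of an α-phosphono-γ-lactone with 4-methylidene-5-oxohexanal, which sets the C6=C7 geometry.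
4. The phosphono lactone comes from (S)-epichlorohydrin, isopropenylmagnesium bromide and triethyl phosphonoacetate (C9 from the chiral pool); the aldehyde from diethyl (2-oxopropyl)phosphonate, 2-(2-bromoethyl)-1,3-dioxolane and formaldehyde.
5. Ring order: temporary γ-lactone first, 11-membered carbocycle second, lactone opened afterwards.

Assumption (locants used in the text): farnesane/humulane numbering, ring C1–C11 with C11 = CMe2, C2 = carbinol carbon, C3 = carbon bearing the exocyclic methylene C15, C6=C7 = ring olefin, C14 = carboxyl carbon on C7, C9 = acyloxy carbon.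

**Route**

Step 1
Reactants: 1 (S)-epichlorohydrin; 2 isopropenylmagnesium bromide
Product: 3 (2S)-1-chloro-4-methylpent-4-en-2-ol
Conditions: CuI (10 mol %), THF, −40 → −20 °C; then 1 M HCl
Reagents that add atoms: isopropenylmagnesium bromide (2), CC(=C)[Mg]Br
Why: CuI-catalysed Grignard opening of the epoxide at its unsubstituted carbon (SN2) leaves the C–Cl bond and the stereocentre untouched, so the (S) centre of 1 becomes C9 of the target.

Step 2
Reactants: 3 (2S)-1-chloro-4-methylpent-4-en-2-ol; 4 triethyl phosphonoacetate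
Product: 6 diethyl [(5S)-5-(2-methylprop-2-en-1-yl)-2-oxooxolan-3-yl]phosphonate, via epoxide 5 (not isolated)
Conditions: NaOEt (2.2 equiv), EtOH, 0 °C → reflux; then AcOH
Reagents that add atoms: triethyl phosphonoacetate (4), CCOC(=O)CP(=O)(OCC)OCC
Why: Base closes the chlorohydrin to epoxide 5 (intramolecular Williamson reaction), the phosphonoacetate anion opens it at the terminal carbon and the alkoxide lactonises, as in the classical malonate–epoxide lactone synthesis; the C–O bond at the stereocentre is never broken.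

Step 3
Reactants: 6 diethyl [(5S)-5-(2-methylprop-2-en-1-yl)-2-oxooxolan-3-yl]phosphonate
Product: 7 diethyl [(5R)-5-(2-chloro-2-methylpropyl)-2-oxooxolan-3-yl]phosphonate
Conditions: HCl (g), CH2Cl2, −20 → 0 °C
Reagents that add atoms: hydrogen chloride, Cl
Why: Markovnikov hydrochlorination of the 1,1-disubstituted alkene gives the tertiary chloride that later serves as the C11 cation precursor; lactone and phosphonate are inert to dry HCl (the descriptor changes only because Cl raises the CIP priority).

Step 4
Reactants: 8 diethyl (2-oxopropyl)phosphonate; 9 2-(2-bromoethyl)-1,3-dioxolane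
Product: 10 diethyl [1-(1,3-dioxolan-2-yl)-4-oxopentan-3-yl]phosphonate
Conditions: NaH, NaI (cat.), THF/DMF, 60 °C
Reagents that add atoms: 2-(2-bromoethyl)-1,3-dioxolane (9), BrCCC1OCCO1
Why: C-alkylation of the sodium salt of a β-keto phosphonate with a primary bromide (iodide-assisted SN2).

Step 5
Reactants: 10 diethyl [1-(1,3-dioxolan-2-yl)-4-oxopentan-3-yl]phosphonate; 11 formaldehyde
Product: 12 5-(1,3-dioxolan-2-yl)-3-methylidenepentan-2-one
Conditions: 37% aq. HCHO, K2CO3, THF/H2O, rt
Reagents that add atoms: formaldehyde (11), C=O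
Why: Horner–Wadsworth–Emmons olefination with formaldehyde under Villieras conditions turns the α-phosphono ketone into the α-methylene ketone.

Step 6
Reactants: 12 5-(1,3-dioxolan-2-yl)-3-methylidenepentan-2-one
Product: 13 4-methylidene-5-oxohexanal
Conditions: 2 M HCl (cat.), THF/H2O, rt
Reagents that add atoms: water, O
Why: Acid-catalysed acetal hydrolysis frees the aldehyde; the enone is stable to dilute acid.

Step 7
Reactants: 7 diethyl [(5R)-5-(2-chloro-2-methylpropyl)-2-oxooxolan-3-yl]phosphonate; 13 4-methylidene-5-oxohexanal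
Product: 14 (3E,5R)-5-(2-chloro-2-methylpropyl)-3-(4-methylidene-5-oxohexylidene)oxolan-2-one
Conditions: NaH (1.0 equiv), THF, 0 °C; then 13, −78 → 0 °C
Reagents that add atoms: none
Why: Horner–Wadsworth–Emmons olefination of the α-phosphono lactone, in which the aldehyde reacts much faster than the hindered enone and the E-alkylidene lactone predominates (C5 cis to C8, the cis-in-ring olefin of the target); the minor Z isomer is removed by chromatography.

Step 8
Reactants: 14 (3E,5R)-5-(2-chloro-2-methylpropyl)-3-(4-methylidene-5-oxohexylidene)oxolan-2-one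
Product: 16 (1E,10S)-8,8-dimethyl-5-methylidene-11-oxabicyclo[8.2.1]tridec-1-ene-6,12-dione, via silyloxydiene 15 (not isolated)
Conditions: TBSOTf, Et3N, CH2Cl2, −78 → 0 °C; then added by syringe pump (12 h) to TiCl4 (4 equiv), 2,6-di-tert-butyl-4-methylpyridine (1 equiv), CH2Cl2 (final 1 mM), −78 °C; aq. NaHCO3
Reagents that add atoms: none
Why: Proposed new method: an 11-membered-ring version of the Reetz α-tert-alkylation (tertiary alkyl chloride + TiCl4 + silyl enol ether, the closest known reaction, established between two molecules and for small rings), in which TiCl4 reversibly ionises the C11–Cl bond, the C11 cation is captured at C1 by the 2-silyloxydiene (the only electron-rich π-system, since the other C=C bonds are electron-poor and the lactone oxygens cannot reach C11) and loss of TBSCl gives the α-methylene ketone; this is the C1–C11 bond of the enzymatic 1,11-cyclisation, with the cation placed on C11 so that C10 ends as CH2, the lactone and the cis-in-ring olefin prefold the chain, high dilution suppresses dimers, ion pairs that do not close return to the chloride, and no stereocentre is formed or touched.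

Step 9
Reactants: 16 (1E,10S)-8,8-dimethyl-5-methylidene-11-oxabicyclo[8.2.1]tridec-1-ene-6,12-dione; 17 allyl bromide
Product: 19 prop-2-en-1-yl (1E,10S)-10-hydroxy-8,8-dimethyl-5-methylidene-6-oxocycloundec-1-ene-1-carboxylate, via cesium carboxylate 18 (not isolated)
Conditions: CsOH·H2O (1.05 equiv), THF/H2O, 0 °C → rt; evaporate; allyl bromide, DMF, 0 °C → rt
Reagents that add atoms: cesium hydroxide, [Cs+].[OH-]; allyl bromide (17), C=CCBr
Why: Saponification of the bridging lactone followed by SN2 O-alkylation of the cesium carboxylate protects C14 without ever activating it, so the freed C9–OH does not relactonise; no bond to C9 is broken.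

Step 10
Reactants: 19 prop-2-en-1-yl (1E,10S)-10-hydroxy-8,8-dimethyl-5-methylidene-6-oxocycloundec-1-ene-1-carboxylate; 20 angelic acid
Product: 21 prop-2-en-1-yl (1E,10S)-8,8-dimethyl-5-methylidene-10-{[(2Z)-2-methylbut-2-enoyl]oxy}-6-oxocycloundec-1-ene-1-carboxylate
Conditions: 2,4,6-trichlorobenzoyl chloride, Et3N, toluene, rt; then 19, 75 °C (no DMAP)
Reagents that add atoms: angelic acid (20), C/C=C(/C)C(=O)O
Why: Yamaguchi-type acylation with the preformed mixed anhydride in the absence of DMAP transfers the angeloyl group without Z to E isomerisation; C9–OH is the only free hydroxyl and its configuration is retained.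

Step 11
Reactants: 21 prop-2-en-1-yl (1E,10S)-8,8-dimethyl-5-methylidene-10-{[(2Z)-2-methylbut-2-enoyl]oxy}-6-oxocycloundec-1-ene-1-carboxylate
Product: 22 prop-2-en-1-yl (1E,6S,10S)-6-hydroxy-8,8-dimethyl-5-methylidene-10-{[(2Z)-2-methylbut-2-enoyl]oxy}cycloundec-1-ene-1-carboxylate
Conditions: (R)-2-methyl-CBS-oxazaborolidine (20 mol %), catecholborane, toluene, −78 → −40 °C; pH 7 buffer
Reagents that add atoms: none
Why: Corey–Bakshi–Shibata reduction, in which the (R)-oxazaborolidine delivers hydride to the enone carbonyl with the α-substituted vinyl group as the large and the CH2 group as the small substituent, giving the (S) allylic alcohol by 1,2-reduction only; the esters are inert to catecholborane at this temperature.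

Step 12
Reactants: 22 prop-2-en-1-yl (1E,6S,10S)-6-hydroxy-8,8-dimethyl-5-methylidene-10-{[(2Z)-2-methylbut-2-enoyl]oxy}cycloundec-1-ene-1-carboxylate
Product: 23 (1E,6S,10S)-6-hydroxy-8,8-dimethyl-5-methylidene-10-{[(2Z)-2-methylbut-2-enoyl]oxy}cycloundec-1-ene-1-carboxylic acid
Conditions: Pd(PPh3)4 (5 mol %), morpholine, THF, rt; aq. citric acid
Reagents that add atoms: none
Why: Tsuji–Trost deallylation, in which zerovalent palladium ionises only the allyl ester and morpholine traps the allyl group; the angelate, the free allylic alcohol and both stereocentres are untouched.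

**Compound list**

1 | (S)-epichlorohydrin, (2S)-2-(chloromethyl)oxirane | ClC[C@@H]1CO1 | starting material
2 | isopropenylmagnesium bromide | CC(=C)[Mg]Br | starting material
3 | (2S)-1-chloro-4-methylpent-4-en-2-ol | ClC[C@@H](O)CC(C)=C | intermediate
4 | triethyl phosphonoacetate | CCOC(=O)CP(=O)(OCC)OCC | starting material
5 | (2S)-2-(2-methylprop-2-en-1-yl)oxirane | C=C(C)C[C@H]1CO1 | intermediate
6 | diethyl [(5S)-5-(2-methylprop-2-en-1-yl)-2-oxooxolan-3-yl]phosphonate (both C3 epimers) | O=C1O[C@@H](CC(C)=C)CC1P(=O)(OCC)OCC | intermediate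
7 | diethyl [(5R)-5-(2-chloro-2-methylpropyl)-2-oxooxolan-3-yl]phosphonate (both C3 epimers) | O=C1O[C@@H](CC(C)(C)Cl)CC1P(=O)(OCC)OCC | intermediate
8 | diethyl (2-oxopropyl)phosphonate | CC(=O)CP(=O)(OCC)OCC | starting material
9 | 2-(2-bromoethyl)-1,3-dioxolane | BrCCC1OCCO1 | starting material
10 | diethyl [1-(1,3-dioxolan-2-yl)-4-oxopentan-3-yl]phosphonate (racemic) | CC(=O)C(CCC1OCCO1)P(=O)(OCC)OCC | intermediate
11 | formaldehyde | C=O | starting material
12 | 5-(1,3-dioxolan-2-yl)-3-methylidenepentan-2-one | CC(=O)C(=C)CCC1OCCO1 | intermediate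
13 | 4-methylidene-5-oxohexanal | CC(=O)C(=C)CCC=O | intermediate
14 | (3E,5R)-5-(2-chloro-2-methylpropyl)-3-(4-methylidene-5-oxohexylidene)oxolan-2-one | O=C1O[C@@H](CC(C)(C)Cl)C/C1=C\CCC(=C)C(C)=O | intermediate
15 | (3E,5R)-3-{5-[(tert-butyldimethylsilyl)oxy]-4-methylidenehex-5-en-1-ylidene}-5-(2-chloro-2-methylpropyl)oxolan-2-one | O=C1O[C@@H](CC(C)(C)Cl)C/C1=C\CCC(=C)C(=C)O[Si](C)(C)C(C)(C)C | intermediate
16 | (1E,10S)-8,8-dimethyl-5-methylidene-11-oxabicyclo[8.2.1]tridec-1-ene-6,12-dione (11-membered carbocycle bridged by the C14–O–C9 lactone) | O=C1O[C@@H]2C/C1=C\CCC(=C)C(=O)CC(C)(C)C2 | intermediate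
17 | allyl bromide, 3-bromoprop-1-ene | C=CCBr | starting material
18 | cesium (1E,10S)-10-hydroxy-8,8-dimethyl-5-methylidene-6-oxocycloundec-1-ene-1-carboxylate | C=C1CC/C=C(/C(=O)[O-])C[C@@H](O)CC(C)(C)CC1=O.[Cs+] | intermediate
19 | prop-2-en-1-yl (1E,10S)-10-hydroxy-8,8-dimethyl-5-methylidene-6-oxocycloundec-1-ene-1-carboxylate | C=C1CC/C=C(/C(=O)OCC=C)C[C@@H](O)CC(C)(C)CC1=O | intermediate
20 | angelic acid, (2Z)-2-methylbut-2-enoic acid | C/C=C(/C)C(=O)O | starting material
21 | prop-2-en-1-yl (1E,10S)-8,8-dimethyl-5-methylidene-10-{[(2Z)-2-methylbut-2-enoyl]oxy}-6-oxocycloundec-1-ene-1-carboxylate | C=C1CC/C=C(/C(=O)OCC=C)C[C@@H](OC(=O)/C(C)=C\C)CC(C)(C)CC1=O | intermediate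
22 | prop-2-en-1-yl (1E,6S,10S)-6-hydroxy-8,8-dimethyl-5-methylidene-10-{[(2Z)-2-methylbut-2-enoyl]oxy}cycloundec-1-ene-1-carboxylate | C=C1CC/C=C(/C(=O)OCC=C)C[C@@H](OC(=O)/C(C)=C\C)CC(C)(C)C[C@@H]1O | intermediate
23 | (1E,6S,10S)-6-hydroxy-8,8-dimethyl-5-methylidene-10-{[(2Z)-2-methylbut-2-enoyl]oxy}cycloundec-1-ene-1-carboxylic acid | C=C1CC/C=C(/C(=O)O)C[C@@H](OC(=O)/C(C)=C\C)CC(C)(C)C[C@@H]1O | target

**Step count**

Total: 12 steps. Longest linear sequence: 9 steps (1 → 3 → 6 → 7 → 14 → 16 → 19 → 21 → 22 → 23; the branch 8 → 10 → 12 → 13 → 14 is equally long).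

**Steps most likely to fail, with fallbacks**

Step 8 (cation–olefin closure of the 11-membered ring). The ring closure has a low effective molarity, so E1 loss from the cation and intermolecular capture may win. The fallback makes the same C1–C11 bond first, between two molecules at normal concentration, and closes the ring afterwards at the C6=C7 olefin. It sets out from 12 and 7: ketone 12 is silylated (TBSOTf, Et3N) to tert-butyl{[5-(1,3-dioxolan-2-yl)-3-methylidenepent-1-en-2-yl]oxy}dimethylsilane F1. F1 is tert-alkylated by chloride 7 (ZnCl2 cat., CH2Cl2, 0 °C, mild enough to leave the dioxolane intact) to diethyl {(5S)-5-[7-(1,3-dioxolan-2-yl)-2,2-dimethyl-5-methylidene-4-oxoheptyl]-2-oxooxolan-3-yl}phosphonate F2. Aqueous HCl in THF frees the aldehyde diethyl [(5S)-5-(2,2-dimethyl-5-methylidene-4,8-dioxooctyl)-2-oxooxolan-3-yl]phosphonate F3. An intramolecular Horner–Wadsworth–Emmons reaction (LiCl, DBU, MeCN, 1 mM), in which the ring size enforces the cis-in-ring olefin, then returns to the route at 16.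

Step 10 (angeloylation). At 75 °C the γ-hydroxy ester 19 may relactonise to 16, and the angelate may partly isomerise to the tiglate. The fallback builds the Z olefin on the substrate instead of transferring it. It sets out from 19, which is acylated at 0 °C (DCC, DMAP cat., CH2Cl2) with 2-[bis(2,2,2-trifluoroethoxy)phosphoryl]propanoic acid to prop-2-en-1-yl (1E,10S)-10-({2-[bis(2,2,2-trifluoroethoxy)phosphoryl]propanoyl}oxy)-8,8-dimethyl-5-methylidene-6-oxocycloundec-1-ene-1-carboxylate F4. A Still–Gennari olefination with acetaldehyde (KHMDS, 18-crown-6, THF, −78 °C) then gives the Z-2-methylbut-2-enoate and returns to the route at 21.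

Step 11 (CBS reduction). The two ketone substituents (α-substituted vinyl against a CH2 next to a quaternary carbon) may be poorly differentiated in the macrocycle; if the sense is simply reversed, the (S)-catalyst is used. The fallback relies on substrate control with recycling. It sets out from 21, which is reduced under Luche conditions (NaBH4, CeCl3·7H2O, MeOH, −40 °C) to 22 together with its C6 epimer prop-2-en-1-yl (1E,6R,10S)-6-hydroxy-8,8-dimethyl-5-methylidene-10-{[(2Z)-2-methylbut-2-enoyl]oxy}cycloundec-1-ene-1-carboxylate F5. The two diastereomers are separated by chromatography; F5 is oxidised back to 21 (Dess–Martin periodinane) and resubmitted, and the route continues from 22.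

**Further compounds**

F1 | step 8 | tert-butyl{[5-(1,3-dioxolan-2-yl)-3-methylidenepent-1-en-2-yl]oxy}dimethylsilane | C=C(O[Si](C)(C)C(C)(C)C)C(=C)CCC1OCCO1
F2 | step 8 | diethyl {(5S)-5-[7-(1,3-dioxolan-2-yl)-2,2-dimethyl-5-methylidene-4-oxoheptyl]-2-oxooxolan-3-yl}phosphonate | O=C1O[C@@H](CC(C)(C)CC(=O)C(=C)CCC2OCCO2)CC1P(=O)(OCC)OCC
F3 | step 8 | diethyl [(5S)-5-(2,2-dimethyl-5-methylidene-4,8-dioxooctyl)-2-oxooxolan-3-yl]phosphonate | O=C1O[C@@H](CC(C)(C)CC(=O)C(=C)CCC=O)CC1P(=O)(OCC)OCC
F4 | step 10 | prop-2-en-1-yl (1E,10S)-10-({2-[bis(2,2,2-trifluoroethoxy)phosphoryl]propanoyl}oxy)-8,8-dimethyl-5-methylidene-6-oxocycloundec-1-ene-1-carboxylate | C=C1CC/C=C(/C(=O)OCC=C)C[C@@H](OC(=O)C(C)P(=O)(OCC(F)(F)F)OCC(F)(F)F)CC(C)(C)CC1=O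
F5 | step 11 | prop-2-en-1-yl (1E,6R,10S)-6-hydroxy-8,8-dimethyl-5-methylidene-10-{[(2Z)-2-methylbut-2-enoyl]oxy}cycloundec-1-ene-1-carboxylate | C=C1CC/C=C(/C(=O)OCC=C)C[C@@H](OC(=O)/C(C)=C\C)CC(C)(C)C[C@H]1O
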